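**Retrosynthetic overview**

- The target comes from the fully assembled flavone by removing two benzyl ethers (A ring) and two MOM ethers (B ring).
- Key disconnection C2–C1′: chromone C2, normally the electrophilic β-carbon, is used as a carbanion (a C2-zincated chromone, i.e. a metalated enol ether or masked acyl anion) and joined to the electrophilic ipso carbon of a B-ring aryl iodide.
- A/C part: chromone from enaminone from acetophenone; the 6,8-OMe groups come from dibromination and copper-mediated methoxylation of 2′,4′,6′-trihydroxyacetophenone.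
- B-ring iodide: from methoxyhydroquinone by bis-MOM protection and ortho-lithiation/iodination at the C–H between OMe and OMOM.
- Ring order: A ring bought, C ring closed in step 4, B ring (bought, functionalised separately) attached last in step 7.

Assumption: the target has no stereocentre and no configurationally stable axis, so it is achiral and there is no enantiomer to select; the route gives the single compound of the given SMILES.

**Route**

Step 1
Reactants: 1 2′,4′,6′-trihydroxyacetophenone
Product: 2 1-(3,5-dibromo-2,4,6-trihydroxyphenyl)ethan-1-one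
Conditions: NBS (2.05 equiv), MeCN, 0 °C → rt
Reagents that add atoms: N-bromosuccinimide, O=C1CCC(=O)N1Br
Why: Electrophilic aromatic bromination; each of the two free ring carbons is ortho/para to three oxygen donors, so both are brominated far faster than the acetyl α-position.

Step 2
Reactants: 2 1-(3,5-dibromo-2,4,6-trihydroxyphenyl)ethan-1-one
Product: 3 1-(2,4,6-trihydroxy-3,5-dimethoxyphenyl)ethan-1-one
Conditions: NaOMe (30% in MeOH, 10 equiv), CuBr (0.3 equiv), DMF, 110 °C, Ar; then aq. HCl
Reagents that add atoms: sodium methoxide, C[O-].[Na+]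
Why: Copper(I)-mediated Ullmann-type methoxylation of aryl bromides flanked by phenoxides, the same exchange that is established for 6,8-dibromo-5,7-dihydroxyflavones; ketone and phenoxides are inert to methoxide.

Step 3
Reactants: 3 1-(2,4,6-trihydroxy-3,5-dimethoxyphenyl)ethan-1-one
Product: 4 1-[4,6-bis(benzyloxy)-2-hydroxy-3,5-dimethoxyphenyl]ethan-1-one
Conditions: BnBr (2.05 equiv), K2CO3 (2.2 equiv), DMF, rt → 40 °C
Reagents that add atoms: benzyl bromide, BrCc1ccccc1
Why: Williamson etherification; the 4-OH and one ortho-OH alkylate while the last ortho-OH is held in a hydrogen bond to the acetyl C=O, and the fully substituted ring cannot be C-benzylated.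

Step 4
Reactants: 4 1-[4,6-bis(benzyloxy)-2-hydroxy-3,5-dimethoxyphenyl]ethan-1-one
Product: 6 5,7-bis(benzyloxy)-6,8-dimethoxy-4H-chromen-4-one, via enaminone 5 (not isolated)
Conditions: DMF-DMA (3 equiv), toluene, 100 °C; concentrate; then AcOH, 80 °C
Reagents that add atoms: N,N-dimethylformamide dimethyl acetal, COC(OC)N(C)C
Why: Condensation of the methyl ketone with the formamide acetal gives the enaminone, and acid-promoted intramolecular oxa-Michael addition with loss of dimethylamine by the free ortho-phenol closes the pyranone ring (enaminone chromone synthesis).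

Step 5
Reactants: 7 2-methoxybenzene-1,4-diol (methoxyhydroquinone)
Product: 8 2-methoxy-1,4-bis(methoxymethoxy)benzene
Conditions: NaH (2.4 equiv), DMF, 0 °C; MOMCl (2.4 equiv), 0 °C → rt, Ar
Reagents that add atoms: chloromethyl methyl ether, COCCl
Why: Williamson-type O-alkylation of both phenoxides; the MOM groups later direct the ortho-metalation and come off with mild acid.

Step 6
Reactants: 8 2-methoxy-1,4-bis(methoxymethoxy)benzene
Product: 10 2-iodo-3-methoxy-1,4-bis(methoxymethoxy)benzene, via aryllithium 9 (not isolated)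
Conditions: n-BuLi (1.15 equiv), THF, 0 °C → rt, 1 h; then I2 (1.2 equiv), THF, −78 °C → rt
Reagents that add atoms: iodine, II
Why: Directed ortho-metalation; the C–H flanked by OMe and OMOM is doubly activated and is deprotonated selectively, and iodinolysis of the aryllithium gives the iodide.

Step 7
Reactants: 6 5,7-bis(benzyloxy)-6,8-dimethoxy-4H-chromen-4-one; 10 2-iodo-3-methoxy-1,4-bis(methoxymethoxy)benzene
Product: 12 5,7-bis(benzyloxy)-6,8-dimethoxy-2-[2-methoxy-3,6-bis(methoxymethoxy)phenyl]-4H-chromen-4-one, via chromon-2-ylzinc chloride 11 (not isolated)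
Conditions: 6 (1.2 equiv), TMPZnCl·LiCl (1.3 equiv), THF, −30 → 25 °C, 1 h; then 10 (1.0 equiv), Pd(OAc)2 (4 mol%), SPhos (8 mol%), THF, 55 °C
Reagents that add atoms: none
Why: The hindered amide base zincates the most acidic sp2 C–H of the chromone (C2, next to the ring oxygen) without attacking the carbonyl, which turns the normally electrophilic β-carbon into a nucleophilic α-alkoxyvinyl zinc centre (masked acyl anion), and Pd/SPhos Negishi cross-coupling joins it to the electrophilic ipso carbon of the doubly ortho-substituted iodide.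

Step 8
Reactants: 12 5,7-bis(benzyloxy)-6,8-dimethoxy-2-[2-methoxy-3,6-bis(methoxymethoxy)phenyl]-4H-chromen-4-one
Product: 13 5,7-dihydroxy-2-(3,6-dihydroxy-2-methoxyphenyl)-6,8-dimethoxy-4H-chromen-4-one (5,7,3′,6′-tetrahydroxy-6,8,2′-trimethoxyflavone)
Conditions: H2 (1 atm), 10% Pd/C, HCl (cat., 1.25 M in MeOH), MeOH–THF 1:1, rt → 40 °C; work-up under Ar
Reagents that add atoms: none
Why: Pd-catalysed hydrogenolysis cleaves the two benzyl ethers and acid-catalysed transacetalisation with methanol removes the two MOM acetals, while aryl methyl ethers and the flavone enone survive these mild conditions; no stereocentre is present or created.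

**Compound list**

1 | 2′,4′,6′-trihydroxyacetophenone | CC(=O)c1c(O)cc(O)cc1O | starting material
2 | 1-(3,5-dibromo-2,4,6-trihydroxyphenyl)ethan-1-one | CC(=O)c1c(O)c(Br)c(O)c(Br)c1O | intermediate
3 | 1-(2,4,6-trihydroxy-3,5-dimethoxyphenyl)ethan-1-one | CC(=O)c1c(O)c(OC)c(O)c(OC)c1O | intermediate
4 | 1-[4,6-bis(benzyloxy)-2-hydroxy-3,5-dimethoxyphenyl]ethan-1-one | CC(=O)c1c(O)c(OC)c(OCc2ccccc2)c(OC)c1OCc1ccccc1 | intermediate
5 | (E)-1-[4,6-bis(benzyloxy)-2-hydroxy-3,5-dimethoxyphenyl]-3-(dimethylamino)prop-2-en-1-one (enaminone) | CN(C)/C=C/C(=O)c1c(O)c(OC)c(OCc2ccccc2)c(OC)c1OCc1ccccc1 | intermediate (not isolated)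
6 | 5,7-bis(benzyloxy)-6,8-dimethoxy-4H-chromen-4-one | O=c1ccoc2c(OC)c(OCc3ccccc3)c(OC)c(OCc3ccccc3)c12 | intermediate
7 | 2-methoxybenzene-1,4-diol (methoxyhydroquinone) | COc1cc(O)ccc1O | starting material
8 | 2-methoxy-1,4-bis(methoxymethoxy)benzene | COCOc1ccc(OCOC)c(OC)c1 | intermediate
9 | [2-methoxy-3,6-bis(methoxymethoxy)phenyl]lithium (aryllithium) | COCOc1ccc(OCOC)c(OC)c1[Li] | intermediate (not isolated)
10 | 2-iodo-3-methoxy-1,4-bis(methoxymethoxy)benzene | COCOc1ccc(OCOC)c(OC)c1I | intermediate
11 | [5,7-bis(benzyloxy)-6,8-dimethoxy-4-oxo-4H-chromen-2-yl]zinc chloride (as LiCl complex) | O=c1cc([Zn]Cl)oc2c(OC)c(OCc3ccccc3)c(OC)c(OCc3ccccc3)c12 | intermediate (not isolated)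
12 | 5,7-bis(benzyloxy)-6,8-dimethoxy-2-[2-methoxy-3,6-bis(methoxymethoxy)phenyl]-4H-chromen-4-one | COCOc1ccc(OCOC)c(OC)c1-c1cc(=O)c2c(OCc3ccccc3)c(OC)c(OCc3ccccc3)c(OC)c2o1 | intermediate
13 | 5,7-dihydroxy-2-(3,6-dihydroxy-2-methoxyphenyl)-6,8-dimethoxy-4H-chromen-4-one | COc1c(O)ccc(O)c1-c1cc(=O)c2c(O)c(OC)c(O)c(OC)c2o1 | target

**Step count**

Total: 8 steps. Longest linear sequence: 6 steps (1, 2, 3, 4, 7, 8); steps 5 and 6 make the B-ring partner in parallel.

**Three steps most likely to fail, with fallbacks**

Step 2 (double copper-mediated methoxylation of a free triphenol; risk of hydrodebromination or oxidative decomposition). The fallback sets out from 2 and rejoins the route at 4, bypassing 3. It makes the C–O bonds by palladium catalysis on a fully O-protected substrate. Compound 2 is perbenzylated (BnBr 3.5 equiv, K2CO3, DMF, 60 °C) to 1-[2,4,6-tris(benzyloxy)-3,5-dibromophenyl]ethan-1-one F1. Both bromides are then exchanged by Pd-catalysed C–O cross-coupling with methanol (tBuBrettPhos-Pd precatalyst, Cs2CO3, toluene, 80 °C) to give 1-[2,4,6-tris(benzyloxy)-3,5-dimethoxyphenyl]ethan-1-one F2. Finally, one of the two equivalent benzyl ethers ortho to the acetyl group is removed by chelation-controlled cleavage with MgBr2·OEt2 (1.1 equiv, toluene/Et2O, 60 °C), which gives 4.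

Step 7 (key coupling; the iodide 10 is electron-rich and doubly ortho-substituted, so oxidative addition and transmetalation with the electron-poor chromonylzinc may stall). The fallback sets out from 11 and 9 and rejoins at 12, with the roles of the two partners exchanged. The zinc reagent 11 is quenched with iodine (THF, 0 °C) to give 5,7-bis(benzyloxy)-2-iodo-6,8-dimethoxy-4H-chromen-4-one F3. The aryllithium 9 is transmetalated with ZnCl2 (THF, 0 °C) to [2-methoxy-3,6-bis(methoxymethoxy)phenyl]zinc chloride F4. Negishi coupling of the electron-rich arylzinc with the reactive vinylogous acyl iodide (Pd2(dba)3/RuPhos, THF, 50 °C) then gives 12.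

Step 8 (one-pot reductive and acidic global deprotection; risk of over-reduction of the C2=C3 bond and of air oxidation of the hydroquinone during catalyst removal). The fallback sets out from 12 and rejoins at 13 by a staged, non-reductive sequence. The MOM groups are removed first with HCl in MeOH (40 °C, no hydrogen) to give 5,7-bis(benzyloxy)-2-(3,6-dihydroxy-2-methoxyphenyl)-6,8-dimethoxy-4H-chromen-4-one F5. The benzyl ethers are then cleaved by Lewis-acid transbenzylation with BCl3 and pentamethylbenzene as cation scavenger (CH2Cl2, −78 °C), which leaves the methyl ethers intact and gives 13.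

**Further compounds**

F1 | step 2 | 1-[2,4,6-tris(benzyloxy)-3,5-dibromophenyl]ethan-1-one | CC(=O)c1c(OCc2ccccc2)c(Br)c(OCc2ccccc2)c(Br)c1OCc1ccccc1
F2 | step 2 | 1-[2,4,6-tris(benzyloxy)-3,5-dimethoxyphenyl]ethan-1-one | CC(=O)c1c(OCc2ccccc2)c(OC)c(OCc2ccccc2)c(OC)c1OCc1ccccc1
F3 | step 7 | 5,7-bis(benzyloxy)-2-iodo-6,8-dimethoxy-4H-chromen-4-one | O=c1cc(I)oc2c(OC)c(OCc3ccccc3)c(OC)c(OCc3ccccc3)c12
F4 | step 7 | [2-methoxy-3,6-bis(methoxymethoxy)phenyl]zinc chloride | COCOc1ccc(OCOC)c(OC)c1[Zn]Cl
F5 | step 8 | 5,7-bis(benzyloxy)-2-(3,6-dihydroxy-2-methoxyphenyl)-6,8-dimethoxy-4H-chromen-4-one | COc1c(O)ccc(O)c1-c1cc(=O)c2c(OCc3ccccc3)c(OC)c(OCc3ccccc3)c(OC)c2o1
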